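The data were computed with made-up constants, and the scatter is random.

Count the chains. Two flasks, autumn and dawn, hold the same initiator and transfer agent but differ in free monomer, and I want the average chain length in each at the end.

| flask | free monomer | transfer agent | initiator | remark | time |
|---|---|---|---|---|---|
| Monday's | 0.33 M | 7.7 mM | 3.9 mM | run made earlier |  |
| Friday's | 0.59 M | 7.7 mM | 3.9 mM | run made earlier |  |
| Tuesday's | 0.55 M | 7.7 mM | 3.9 mM | run made earlier |  |
| autumn | 0.77 M | 7.70 mM | 3.9 mM |  | 3.0 d |
| dawn | 0.40 M | 7.70 mM | 3.9 mM |  | 3.0 d |

| run | time / h | monomer in chains / % |
|---|---|---|
| Monday's | 3.00 | 66.2 |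
| Monday's | 5.00 | 85.5 |
| Monday's | 10.0 | 95.7 |
| Monday's | 20.0 | 98.2 |
| Monday's | 40.0 | 99.0 |
| Friday's | 8.00 | 97.3 |
| Friday's | 15.0 | 98.7 |
| Friday's | 20.0 | 98.3 |
| Friday's | 30.0 | 99.8 |
| Friday's | 40.0 | 98.9 |
| Tuesday's | 8.00 | 97.2 |
| Tuesday's | 15.0 | 98.8 |
| Tuesday's | 20.0 | 98.6 |
| Tuesday's | 30.0 | 99.1 |
| Tuesday's | 40.0 | 98.3 |

(readings scatter by 0.5 percentage points)

- the average divides the monomer in chains by the number of chains begun, living and dead together
- the earlier runs were read with a standard deviation of 0.5 percentage points
- the earlier runs do not show the number of chains; that part of a forecast is a guess

1. which of the two ends with the longer chains by the average number of monomer units in a chain (chains begun, living or dead) ("neither" if they lie within 10%) (autumn / dawn / neither)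
2. average number of monomer units in a chain (chains begun, living or dead) at the end, autumn
3. average number of monomer units in a chain (chains begun, living or dead) at the end, dawn

Monday's run reads 99.0% at 40.0 h and Friday's 98.9%, so I take the same high conversion in both flasks, though 0.77 M lies above the charges tried. Length then goes as free monomer charged over chains begun. I turn the question round: for autumn to lose its lead beyond the 10% margin, it would have to begin 1.75 times as many chains as dawn.

The readings do not show chains, so I guess that each chain begun costs one initiator, the smaller charge, and that transfer agent begins none. The balance then says chains begun equal initiator used, which cannot exceed 3.9 mM. In autumn r = 197, the free monomer charged per initiator charged, and in dawn it is 103; these are the shortest lengths my guess allows, give or take conversion. Even with autumn using its whole initiator charge, dawn would have to use under 57.1% of its own to come within the margin. I have no ground for so wide a gap, so I commit to autumn, with lengths above r.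

The forecast, saying “Autumn is clearly longer”, gives autumn with 61 and 32, below my r in autumn and in dawn.

The flask gives autumn, at 287 in autumn and 170 in dawn.

    free monomer + initiator → living end + monomer in chains (k = 0.0120 /M/min)
    free monomer + living end → monomer in chains + living end, rate k2*[living end]*[free monomer] (k = 8.59 /M/min)
    living end + transfer agent → dead chain (kL = 0.608 /M/min)
    monomer in chains → over-reaction product (k = 1.73 × 10⁻⁶ /min)

In autumn at 0.0589 d, free monomer has a half-life of 0.94 h by growth, shorter than the 0.10 d of initiator by the starting step. At 3.0 d in autumn free monomer, the limiting reagent, stands at 0.24% of its charge and initiator at 32%, so r, times the 99.0% in chains and divided by the 68.0% of initiator used, gives 287. The flask like autumn with 0.46 M of free monomer has r = 118, keeps 39% of its initiator and ends at 190.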